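Write the balance of the starting material, the limiting reagent of Sunday's flask (80.0 mM against 160 mM of partner), as a logarithm, because the partner stays in excess and the catalyst then shows in the slope.

| setting | Sunday's | Thursday's | Saturday's | Wednesday's |
|---|---|---|---|---|
| starting material | 80.0 mM | 48.0 mM | 80.0 mM | 80.0 mM |
| partner | 160 mM | 128 mM | 320 mM | 160 mM |
| free catalyst | 4.00 mM | 4.00 mM | 4.00 mM | 4.00 mM |
| time |  |  |  | 40 min |

| run | time / min | [starting material] / mM |
|---|---|---|
| Sunday's run | 0.75 | 65.7 |
| Sunday's run | 2.3 | 37.8 |
| Sunday's run | 4.4 | 22.8 |
| Sunday's run | 6.9 | 14.7 |
| Sunday's run | 9.9 | 10.5 |
| Thursday's run | 0.75 | 41.0 |
| Thursday's run | 2.3 | 25.0 |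
| Thursday's run | 4.4 | 15.1 |
| Thursday's run | 6.9 | 9.8 |
| Thursday's run | 9.9 | 7.0 |
| Saturday's run | 0.75 | 55.2 |
| Saturday's run | 2.3 | 20.1 |
| Saturday's run | 4.4 | 8.7 |
| Saturday's run | 6.9 | 6.0 |
| Saturday's run | 9.9 | 3.8 |

(readings scatter by 0.4 mM)

- Overall: starting material + partner -> product, with free catalyst as catalyst.
- Constant volume, constant temperature.
- An order is taken over about fifteen percent of the charge, up and down.

* the exponent of [starting material] in the starting rate at the charge of the Sunday's run (at the point where two percent of the starting material have become product) (one fixed amount of product, the same in the runs compared)
* the exponent of [partner] in the starting rate at the charge of the Sunday's run (at the point where two percent of the starting material have become product)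
* the Thursday's run starts with 32.0 mM less of starting material and of partner than the Sunday's run, and with no product. Compared where both hold the same amount of starting material, once fifteen percent of what the Thursday's run was charged with has turned into product, is the Thursday's run faster, slower or alike (within a tenth)?
* starting material in the Wednesday's run at 40 min, as a share of the starting material charged

depth = ln(starting material charged / starting material present)
slope of depth against time = working constant × partner

The slope is a pseudo-first-order constant, and the working constant tracks the catalyst. Sunday's readings give a ladder of times.

On the fastest rung the catalyst wakes: the slope up to 0.75 min is 0.263 /min, lower than the 0.357 /min that follows.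

On the next rung the starting material goes, with a halving time of 1.94 min at that top slope.

On the slowest rung the catalyst fades. The working constant is 2.18 /M/min at depth 1.00 and 1.21 /M/min at depth 1.86, a halving time of 5.94 min, slower than the conversion.

If partner drives the loss of catalyst as it drives the work, partner cancels and the working constant falls on one straight line against depth. Saturday's flask, with twice the partner, tests this: it reads 2.35 /M/min at depth 0.876, where Sunday's line reads 2.32 /M/min.

The line ends at the reach:

reach = later depth + later constant × depth gained / constant lost = 2.93

The reach, the depth at which the working constant comes to zero, is the quantity to carry. Wednesday's 40 min lies 5.06 catalyst halving times past the last reading, so this reckoning puts that flask close to its reach, with 5.31% of the starting material remaining.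

The forecast gives orders of 0.6 and 0.6, calls Thursday's flask alike, and leaves 6.5%, more than this reckoning. Its ground is “a clock on the catalyst”, read from first-order slopes that match at equal times.

The flask gives orders of 0.60 and 0.58, Thursday's flask alike at a ratio of 1.0, and 4.28% remaining in Wednesday's flask.

    active catalyst + starting material + partner → product + active catalyst (852.0 /M²/min)
    active catalyst + partner → spent catalyst + partner (1.056 /M/min)
    free catalyst → active catalyst (2.382 /min)

In Sunday's charge the free catalyst turned active over about 0.420 min while the starting material was already going, the product reached half of the charge at 2.11 min, and active catalyst turned spent alongside the making of product, the constants putting the reach at 3.23. Wednesday's flask, with Sunday's charge, stands at depth 3.15 at 40 min, which is 97.5% of that reach, while Saturday's flask, with twice the partner, reads depth 3.05 at 9.9 min, already 94.4% of it.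

The readings come from a simulation on assumed constants; the scatter is artificial.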